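The data come from a simulation with constants of no real substance; the scatter is artificial.

Which flask ends with more first product, Thursday's, concentrated and long, or Friday's, dilute and short?

in all of them: gas 61 mM (held)
- larch: substrate 0.076 M; run made earlier
- birch: substrate 0.39 M; run made earlier
- Thursday's: substrate 0.50 M; time 8.0 h
- Friday's: substrate 0.12 M; time 2.5 h

- larch (time / h: first product / %, substrate / %): 0.333: 2.9, 93.6; 0.833: 10.9, 71.1; 1.50: 20.9, 45.7; 2.50: 30.2, 22.1; 3.00: 31.3, 15.9; 4.00: 34.3, 9.0; 6.00: 33.3, 1.3
- birch (time / h: first product / %, substrate / %): 0.333: 3.2, 95.0; 0.833: 6.9, 80.8; 1.50: 11.4, 62.2; 2.50: 15.9, 40.8; 3.00: 19.4, 32.3; 4.00: 19.7, 19.3; 6.00: 22.7, 6.5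

(scatter of a reading: 1 percentage point)

- the flask that ends with the higher amount of first product, in percent of the substrate charged, or "neither" when 2 percentage points or less lies between them (Thursday's / Friday's / neither)
- final first product, as a percentage of the substrate charged, in Thursday's
- final first product, as a percentage of the substrate charged, in Friday's

- a species is counted by the substrate in it: one side product counts as two
- at the start none of reagent is dissolved
- the numbers in the tables scatter with a standard deviation of 1 percentage point
- reactions considered so far: substrate + reagent -> first product + by-product; substrate + reagent -> other mono adduct + by-product; reagent + first product -> bis adduct + by-product; reagent + other mono adduct -> bis adduct + by-product; gas <-> reagent; substrate + first product -> side product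

*What do you divide?* First product held by substrate consumed, both as percent of the charge. The ratio still moves as a flask runs on, so I set larch and birch side by side at one and the same time. At 2.50 h larch gives 0.388 and birch 0.269, so the richer charge holds less than the dilute one.

*And Friday's?* Its charge of 0.12 M lies between theirs, so I draw a straight line in the charge. That gives the keep of Friday's, first product held per substrate consumed, the overall selectivity, as 0.371. The same line gives 24.7 % of substrate left, so I reckon 27.9 %.

*Thursday's?* The last readings, at 6.00 h, give 0.337 for larch and 0.243 for birch. Carried on to 0.50 M, the line gives 0.210, which is 21.0 % if I count the charge as consumed.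

*Where is that weak?* It runs beyond birch's charge, and it is read before 8.0 h. Larch's keep also sinks with time, 0.337 being less than 0.388, so Thursday's could come lower. That widens my gap, which already exceeds the margin.

The forecast says Friday's, with 20 % (16.5 % to 23 %) for Thursday's and 27.5 % (24.5 % to 30 %) for Friday's, on the ground that “Birch's lower yield points to the substrate + first product side reaction”.

The flasks give Friday's: 20.1 % in Thursday's and 27.1 % in Friday's.

    substrate + reagent → first product + by-product (k = 0.00150 M⁻¹ s⁻¹)
    substrate + reagent → other mono adduct + by-product (k = 0.00210 M⁻¹ s⁻¹)
    reagent + first product → bis adduct + by-product (k = 1.30 × 10⁻⁴ M⁻¹ s⁻¹)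
    reagent + other mono adduct → bis adduct + by-product (k = 0.00160 M⁻¹ s⁻¹)
    gas ⇌ reagent, rate k5*(csat - [reagent]) (kL = 8.10 × 10⁻⁴ s⁻¹)
    substrate + first product → side product (k = 2.70 × 10⁻⁴ M⁻¹ s⁻¹)

Neither flask has come to rest. Thursday's at 8.00 h keeps 0.205, against the reckoned 0.210, with 1.8 % of its substrate left, yet at 80.0 h first product stands at 2.72 %, a keep of 0.0272, and bis adduct has gone from 35.5 % to 70.4 %. Friday's keeps 0.366, against the reckoned 0.371. Read at 10 h, with 0.080 % of substrate left, it keeps 0.299, and at 25.0 h its first product stands at 19.5 %, a keep of 0.195.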